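**Retrosynthetic overview**
- Target ⇐ desilylation and α-methylenation (C-17) of a tetracyclic β-keto lactone.
- Rings C and D ⇐ one SmI2 ketyl–olefin/Claisen cascade on an α-alkylated unsaturated spirolactone; the (S)-side chain (organocatalytic α-allylation of methyl 4-oxobutanoate) is attached by Negishi coupling.
- Spiro δ-lactone (C-9–C-10 bond, quaternary C-10) ⇐ reductive radical 1,2-vinyl shift that expands a γ-cyclohexenyl butenolide by one ring atom (key step).
- Butenolide ⇐ Nozaki–Hiyama–Kishi union of the ring A enal with ethyl (Z)-3-iodoacrylate; ring A ⇐ catalytic asymmetric Diels–Alder (C-4, C-5), CHO→CH3, allylic oxidation.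
- Ring order: A, then butenolide, then spiro lactone by ring expansion, then C and D together.

Assumption: kaurane locants (C-1 to C-20) are used only as atom labels; TBS = tert-butyl(dimethyl)silyl; the five numbered starting materials are taken as purchasable.

Step 1
Reactants: 1 2-methylidenepropane-1,3-diol
Product: 2 2-(TBSOCH2)prop-2-en-1-ol
Conditions: NaH (1.0 equiv), THF, 0 °C; then TBSCl (1.0 equiv), 0 → 23 °C
Reagents that add atoms: tert-butyl(chloro)dimethylsilane (TBSCl), CC(C)(C)[Si](C)(C)Cl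
Why: Monosilylation of a symmetrical diol through its monosodium alkoxide (O-silylation); no stereocentre is formed.

Step 2
Reactants: 2 2-(TBSOCH2)prop-2-en-1-ol
Product: 3 2-(TBSOCH2)prop-2-enal
Conditions: MnO2 (10 equiv), CH2Cl2, 23 °C
Reagents that add atoms: none
Why: MnO2 oxidation of a primary allylic alcohol to the enal; the silyl ether is inert.

Step 3
Reactants: 4 (2E)-3-methylpent-2-en-4-yn-1-ol
Product: 5 tert-butyl(dimethyl){[(2E)-3-methylpent-2-en-4-yn-1-yl]oxy}silane
Conditions: TBSCl, imidazole, DMF, 23 °C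
Reagents that add atoms: tert-butyl(chloro)dimethylsilane (TBSCl), CC(C)(C)[Si](C)(C)Cl
Why: Standard O-silylation; the E alkene is untouched.

Step 4
Reactants: 5 tert-butyl(dimethyl){[(2E)-3-methylpent-2-en-4-yn-1-yl]oxy}silane
Product: 6 tert-butyl(dimethyl){[(2E)-3-methylpenta-2,4-dien-1-yl]oxy}silane
Conditions: H2 (1 atm), Pd/CaCO3 poisoned with Pb(OAc)2, quinoline, hexane, 23 °C
Reagents that add atoms: none
Why: Lindlar semihydrogenation of the terminal alkyne gives the vinyl group and leaves the E-trisubstituted alkene, so the CH2OTBS group sits "outside" on the diene.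

Step 5
Reactants: 6 tert-butyl(dimethyl){[(2E)-3-methylpenta-2,4-dien-1-yl]oxy}silane and 3 2-(TBSOCH2)prop-2-enal
Product: 7 (1R,2S)-1,2-bis(TBSOCH2)-3-methylcyclohex-3-ene-1-carbaldehyde (CHO cis to the neighbouring CH2OTBS)
Conditions: 3 (1.5 equiv), (R)-o-tolyl-CBS-oxazaborolidine·HNTf2 (20 mol %; mirror-image catalyst if the facial sense must be reversed), CH2Cl2, −78 → −40 °C
Reagents that add atoms: none
Why: Catalytic asymmetric Diels–Alder reaction of a 2-substituted acrolein, in which the enal β-carbon bonds first to the unsubstituted diene terminus ("ortho" adduct), the endo transition state places CHO cis to the E-terminal CH2OTBS (C-4/C-5 relative configuration) and the oxazaborolidinium shields one enal face (absolute configuration).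

Step 6
Reactants: 7 (1R,2S)-1,2-bis(TBSOCH2)-3-methylcyclohex-3-ene-1-carbaldehyde
Product: 9 (5S,6S)-5,6-bis(TBSOCH2)-1,5-dimethylcyclohex-1-ene, via N-silylhydrazone 8 (not isolated)
Conditions: TBSNHNHTBS, Sc(OTf)3 (1 mol %), 23 °C; then KOt-Bu (0.3 equiv), t-BuOH, DMSO, 23 → 100 °C
Reagents that add atoms: 1,2-bis(tert-butyldimethylsilyl)hydrazine (retained in 8 only), CC(C)(C)[Si](C)(C)NN[Si](C)(C)C(C)(C)C
Why: Wolff–Kishner reduction in the mild N-silylhydrazone variant turns the endo CHO into the C-19 methyl, so the methyl ends cis and the CH2OTBS trans to the C-5 CH2OTBS with no stereocentre touched.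

Step 7
Reactants: 9 (5S,6S)-5,6-bis(TBSOCH2)-1,5-dimethylcyclohex-1-ene
Product: 11 (5S,6R)-5,6-bis(TBSOCH2)-5-methylcyclohex-1-ene-1-carbaldehyde, via allylic alcohol 10 (not isolated)
Conditions: SeO2 (1.3 equiv), pyridine (0.2 equiv), 1,4-dioxane, 80 °C
Reagents that add atoms: selenium dioxide, O=[Se]=O
Why: Riley allylic oxidation (ene reaction then [2,3]-shift) attacks the vinylic CH3 on the more substituted alkene terminus (CH3 preferred over the hindered tertiary C-5–H) and over-oxidises the alcohol to the enal.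

Step 8
Reactants: 11 (5S,6R)-5,6-bis(TBSOCH2)-5-methylcyclohex-1-ene-1-carbaldehyde and 12 ethyl (2Z)-3-iodoprop-2-enoate
Product: 14 5-[(5S,6R)-5,6-bis(TBSOCH2)-5-methylcyclohex-1-en-1-yl]furan-2(5H)-one (both epimers at the furanone CH), via hydroxy ester 13 (not isolated)
Conditions: CrCl2 (4 equiv), NiCl2 (2 mol %), DMF, 23 °C
Reagents that add atoms: none
Why: Nozaki–Hiyama–Kishi addition of the alkenyl (trivalent) chromium species to the aldehyde gives a (Z)-γ-hydroxy enoate that lactonises at once; the new CH–O centre is formed unselectively and is erased in step 9.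

Step 9
Reactants: 14 5-[(5S,6R)-5,6-bis(TBSOCH2)-5-methylcyclohex-1-en-1-yl]furan-2(5H)-one
Product: 15 (6R,7R,8S)-7,8-bis(TBSOCH2)-8-methyl-2-oxaspiro[5.5]undec-4-en-3-one
Conditions: Fe(acac)3 (20 mol %), PhSiH3 (2.5 equiv, syringe pump), 4-tert-butylbenzenethiol (10 mol %), EtOH/THF, 50 °C
Reagents that add atoms: none
Why: Proposed new method: hydrogen-atom transfer from an iron hydride to C-1 gives the tertiary C-10 radical, which closes 3-exo onto the butenolide β-carbon (C-9) to an ester-stabilised cyclopropylcarbinyl radical and reopens by scission of the old C-9–C-20 bond to the α-acyloxyalkyl radical of the ring-expanded δ-lactone, which the thiol reduces, so that C-9 shifts from C-20 to C-10 anti to the neighbouring CH2OTBS and sets the spiro stereocentre; the closest known reaction types are the Dowd–Beckwith ring expansion, radical 1,2-vinyl (neophyl-type) migrations and iron-hydride Giese couplings of trisubstituted alkenes.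

Step 10
Reactants: 15 (6R,7R,8S)-7,8-bis(TBSOCH2)-8-methyl-2-oxaspiro[5.5]undec-4-en-3-one
Product: 16 (6S,7R,8S)-4-iodo-7,8-bis(TBSOCH2)-8-methyl-2-oxaspiro[5.5]undec-4-en-3-one
Conditions: I2 (2 equiv), pyridine, CH2Cl2, 23 → 40 °C
Reagents that add atoms: iodine, II
Why: Johnson α-iodination of the enoate (Baylis–Hillman-type pyridine addition, iodination, elimination); no stereocentre is affected.

Step 11
Reactants: 17 methyl 4-oxobutanoate and 18 trimethyl(prop-2-en-1-yl)silane
Product: 19 methyl (3S)-3-formylhex-5-enoate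
Conditions: (2S,5S)-5-benzyl-2-tert-butyl-3-methylimidazolidin-4-one·CF3CO2H (20 mol %; enantiomer chosen to give the 3S aldehyde), (NH4)2Ce(NO3)6 (2 equiv), NaHCO3, H2O, DME, −20 °C
Reagents that add atoms: none
Why: Organocatalytic SOMO α-allylation, in which the enamine radical cation is trapped by the allylsilane on the face left open by the imidazolidinone, setting the future C-13 stereocentre.

Step 12
Reactants: 19 methyl (3S)-3-formylhex-5-enoate
Product: 20 methyl (3S)-3-(hydroxymethyl)hex-5-enoate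
Conditions: NaBH4, MeOH, −20 °C, neutral work-up (used directly)
Reagents that add atoms: none
Why: Chemoselective borohydride reduction of the aldehyde beside the ester; the stereocentre is not epimerisable after reduction.

Step 13
Reactants: 20 methyl (3S)-3-(hydroxymethyl)hex-5-enoate
Product: 21 methyl (3S)-3-(iodomethyl)hex-5-enoate
Conditions: I2, PPh3, imidazole, CH2Cl2, 0 °C
Reagents that add atoms: iodine, II
Why: Appel iodination of the primary alcohol, done quickly so that the γ-hydroxy ester does not lactonise.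

Step 14
Reactants: 21 methyl (3S)-3-(iodomethyl)hex-5-enoate and 16 (6S,7R,8S)-4-iodo-7,8-bis(TBSOCH2)-8-methyl-2-oxaspiro[5.5]undec-4-en-3-one
Product: 23 methyl (3R)-3-{[(6R,7R,8S)-7,8-bis(TBSOCH2)-8-methyl-3-oxo-2-oxaspiro[5.5]undec-4-en-4-yl]methyl}hex-5-enoate, via alkylzinc iodide 22 (not isolated)
Conditions: 21, Zn dust, LiCl, THF, 40 °C; then 16, Pd(OAc)2 (5 mol %), SPhos (10 mol %), THF/NMP, 23 °C
Reagents that add atoms: zinc (retained in 22 only), [Zn]
Why: Negishi sp3–sp2 cross-coupling of a functionalised primary alkylzinc with the α-iodo enoate, which tolerates ester, lactone and alkene and leaves every stereocentre untouched.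

Step 15
Reactants: 23 methyl (3R)-3-{[(6R,7R,8S)-7,8-bis(TBSOCH2)-8-methyl-3-oxo-2-oxaspiro[5.5]undec-4-en-4-yl]methyl}hex-5-enoate
Product: 25 methyl (3S)-3-{[(6R,7R,8S)-7,8-bis(TBSOCH2)-8-methyl-3-oxo-2-oxaspiro[5.5]undec-4-en-4-yl]methyl}-5-oxopentanoate, via ozonide 24 (not isolated)
Conditions: O3, CH2Cl2, −78 °C (Sudan red end point); then Me2S, −78 → 23 °C
Reagents that add atoms: ozone, [O-][O+]=O
Why: Ozonolysis is selective for the electron-rich terminal alkene over the electron-poor, hindered enoate and unveils the C-11 aldehyde.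

Step 16
Reactants: 25 methyl (3S)-3-{[(6R,7R,8S)-7,8-bis(TBSOCH2)-8-methyl-3-oxo-2-oxaspiro[5.5]undec-4-en-4-yl]methyl}-5-oxopentanoate
Product: 27 tetracyclic β-keto lactone (target skeleton without the exocyclic methylene, C-6 and C-18 oxygens as TBS ethers, C-11 OH free), via samarium enolate 26 (not isolated)
Conditions: SmI2 (2.2 equiv), THF, −78 → 23 °C (no proton source); aq. NH4Cl
Reagents that add atoms: samarium diiodide (retained in 26 only), I[Sm]I
Why: Ketyl–olefin 6-endo cyclisation then intramolecular Claisen (Dieckmann-type) acylation, in which the ketyl carbon adds to C-9 from the lactone face on the C-1 side (away from C-5 and its CH2OTBS) with the samarium-bound oxygen chelated to the lactone carbonyl (C-11 OH cis to C-10) and the ester arm equatorial, and the regiospecific trivalent samarium enolate then closes ring D from the only face the tether reaches (C-8, matched with the preset C-13).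

Step 17
Reactants: 27 tetracyclic β-keto lactone bis-TBS ether
Product: 29 bis-TBS ether of the target (16-methylidene-15-ketone), via Mannich base 28 (not isolated)
Conditions: (CH2O)n, N-methylanilinium trifluoroacetate (1.5 equiv), THF, 65 °C
Reagents that add atoms: formaldehyde (as paraformaldehyde), C=O; N-methylaniline (as its trifluoroacetate, retained in 28 only), CNc1ccccc1
Why: Mannich reaction and β-elimination (direct α-methylenation) at C-16, the only enolisable position of the ketone because C-8 is quaternary.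

Step 18
Reactants: 29 bis-TBS ether of the target
Product: 30 target CNP0152458.1
Conditions: HF·pyridine, THF/pyridine, 0 → 23 °C
Reagents that add atoms: none
Why: Fluoride-mediated cleavage of the two primary TBS ethers under mildly acidic conditions that spare the α-methylene ketone and the lactone.

**Compound list**
1 | 2-methylidenepropane-1,3-diol | C=C(CO)CO | starting material
2 | 2-(TBSOCH2)prop-2-en-1-ol | C=C(CO)CO[Si](C)(C)C(C)(C)C | intermediate
3 | 2-(TBSOCH2)prop-2-enal | C=C(C=O)CO[Si](C)(C)C(C)(C)C | intermediate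
4 | (2E)-3-methylpent-2-en-4-yn-1-ol | C#C/C(C)=C/CO | starting material
5 | TBS ether of 4 | C#C/C(C)=C/CO[Si](C)(C)C(C)(C)C | intermediate
6 | tert-butyl(dimethyl){[(2E)-3-methylpenta-2,4-dien-1-yl]oxy}silane | C=C/C(C)=C/CO[Si](C)(C)C(C)(C)C | intermediate
7 | (1R,2S)-1,2-bis(TBSOCH2)-3-methylcyclohex-3-ene-1-carbaldehyde | CC1=CCC[C@](C=O)(CO[Si](C)(C)C(C)(C)C)[C@H]1CO[Si](C)(C)C(C)(C)C | intermediate
8 | N-(tert-butyldimethylsilyl)hydrazone of 7 | CC1=CCC[C@](C=NN[Si](C)(C)C(C)(C)C)(CO[Si](C)(C)C(C)(C)C)[C@H]1CO[Si](C)(C)C(C)(C)C | intermediate (not isolated)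
9 | (5S,6S)-5,6-bis(TBSOCH2)-1,5-dimethylcyclohex-1-ene | CC1=CCC[C@](C)(CO[Si](C)(C)C(C)(C)C)[C@H]1CO[Si](C)(C)C(C)(C)C | intermediate
10 | [(5S,6R)-5,6-bis(TBSOCH2)-5-methylcyclohex-1-en-1-yl]methanol | OCC1=CCC[C@](C)(CO[Si](C)(C)C(C)(C)C)[C@H]1CO[Si](C)(C)C(C)(C)C | intermediate (not isolated)
11 | (5S,6R)-5,6-bis(TBSOCH2)-5-methylcyclohex-1-ene-1-carbaldehyde | O=CC1=CCC[C@](C)(CO[Si](C)(C)C(C)(C)C)[C@H]1CO[Si](C)(C)C(C)(C)C | intermediate
12 | ethyl (2Z)-3-iodoprop-2-enoate | I/C=C\C(=O)OCC | starting material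
13 | ethyl (2Z)-4-[(5S,6R)-5,6-bis(TBSOCH2)-5-methylcyclohex-1-en-1-yl]-4-hydroxybut-2-enoate (both C-4 epimers) | CCOC(=O)/C=C\C(O)C1=CCC[C@](C)(CO[Si](C)(C)C(C)(C)C)[C@H]1CO[Si](C)(C)C(C)(C)C | intermediate (not isolated)
14 | 5-[(5S,6R)-5,6-bis(TBSOCH2)-5-methylcyclohex-1-en-1-yl]furan-2(5H)-one (both epimers) | O=C1OC(C=C1)C1=CCC[C@](C)(CO[Si](C)(C)C(C)(C)C)[C@H]1CO[Si](C)(C)C(C)(C)C | intermediate
15 | (6R,7R,8S)-7,8-bis(TBSOCH2)-8-methyl-2-oxaspiro[5.5]undec-4-en-3-one | O=C1OC[C@@]2(C=C1)CCC[C@](C)(CO[Si](C)(C)C(C)(C)C)[C@H]2CO[Si](C)(C)C(C)(C)C | intermediate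
16 | (6S,7R,8S)-4-iodo-7,8-bis(TBSOCH2)-8-methyl-2-oxaspiro[5.5]undec-4-en-3-one | O=C1OC[C@@]2(C=C1I)CCC[C@](C)(CO[Si](C)(C)C(C)(C)C)[C@H]2CO[Si](C)(C)C(C)(C)C | intermediate
17 | methyl 4-oxobutanoate | COC(=O)CCC=O | starting material
18 | trimethyl(prop-2-en-1-yl)silane | C=CC[Si](C)(C)C | starting material
19 | methyl (3S)-3-formylhex-5-enoate | COC(=O)C[C@@H](C=O)CC=C | intermediate
20 | methyl (3S)-3-(hydroxymethyl)hex-5-enoate | COC(=O)C[C@@H](CO)CC=C | intermediate
21 | methyl (3S)-3-(iodomethyl)hex-5-enoate | COC(=O)C[C@@H](CI)CC=C | intermediate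
22 | [(2S)-2-(2-methoxy-2-oxoethyl)pent-4-en-1-yl]zinc iodide | COC(=O)C[C@@H](C[Zn]I)CC=C | intermediate (not isolated)
23 | methyl (3R)-3-{[(6R,7R,8S)-7,8-bis(TBSOCH2)-8-methyl-3-oxo-2-oxaspiro[5.5]undec-4-en-4-yl]methyl}hex-5-enoate | O=C1OC[C@@]2(C=C1C[C@@H](CC=C)CC(=O)OC)CCC[C@](C)(CO[Si](C)(C)C(C)(C)C)[C@H]2CO[Si](C)(C)C(C)(C)C | intermediate
24 | ozonide (1,2,4-trioxolane) of the terminal alkene of 23 | O=C1OC[C@@]2(C=C1C[C@@H](CC3OCOO3)CC(=O)OC)CCC[C@](C)(CO[Si](C)(C)C(C)(C)C)[C@H]2CO[Si](C)(C)C(C)(C)C | intermediate (not isolated)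
25 | methyl (3S)-3-{[(6R,7R,8S)-7,8-bis(TBSOCH2)-8-methyl-3-oxo-2-oxaspiro[5.5]undec-4-en-4-yl]methyl}-5-oxopentanoate | O=C1OC[C@@]2(C=C1C[C@@H](CC=O)CC(=O)OC)CCC[C@](C)(CO[Si](C)(C)C(C)(C)C)[C@H]2CO[Si](C)(C)C(C)(C)C | intermediate
26 | ring C-closed bis(diiodosamarium) alkoxide/lactone enolate | COC(=O)C[C@@H]1C[C@@H](O[Sm](I)I)[C@H]2[C@@]3(CCC[C@](C)(CO[Si](C)(C)C(C)(C)C)[C@H]3CO[Si](C)(C)C(C)(C)C)COC(O[Sm](I)I)=C2C1 | intermediate (not isolated)
27 | tetracyclic β-keto lactone, bis-TBS ether, C-16 unsubstituted | C1C(=O)[C@]23C[C@H]1C[C@@H](O)[C@H]2[C@@]1(CCC[C@](C)(CO[Si](C)(C)C(C)(C)C)[C@H]1CO[Si](C)(C)C(C)(C)C)COC3=O | intermediate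
28 | C-16 (N-methylanilino)methyl Mannich base of 27 | CN(c1ccccc1)CC1C(=O)[C@]23C[C@H]1C[C@@H](O)[C@H]2[C@@]1(CCC[C@](C)(CO[Si](C)(C)C(C)(C)C)[C@H]1CO[Si](C)(C)C(C)(C)C)COC3=O | intermediate (not isolated)
29 | bis-TBS ether of the target | C=C1C(=O)[C@]23C[C@H]1C[C@@H](O)[C@H]2[C@@]1(CCC[C@](C)(CO[Si](C)(C)C(C)(C)C)[C@H]1CO[Si](C)(C)C(C)(C)C)COC3=O | intermediate
30 | CNP0152458.1 (4S,5R,8S,9S,10S,11R,13S) | C=C1C(=O)[C@]23C[C@H]1C[C@@H](O)[C@H]2[C@@]1(CCC[C@](C)(CO)[C@H]1CO)COC3=O | target

**Step count:** 18 steps in total. Longest linear sequence: 13 steps (steps 3–10 and 14–18).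

**Steps most likely to fail and their fallbacks**

The first is step 9, the proposed ring expansion. The tertiary radical may be reduced before it rearranges, or the cyclopropylcarbinyl radical may reopen only backwards. The fallback uses known chemistry, sets out from enal 11 and comes back at 15. Luche reduction (NaBH4, CeCl3·7H2O, MeOH) gives the allylic alcohol 10. An Fe(acac)3/PhSiH3 Giese coupling of 10 with methyl acrylate (EtOH/ethylene glycol, 60 °C) gives the hydroxy ester F1, which lactonises in the flask to the saturated spirolactone F2, the radical again being attacked anti to the CH2OTBS group. LiN(i-Pr)2 and PhSeBr give the α-phenylselanyl lactone F3, and H2O2/pyridine gives 15 by selenoxide elimination.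

The second is step 10, the α-iodination. Pyridine addition to the β-carbon next to the quaternary spiro centre may be too slow. The fallback sets out from 15 and comes back at 23, so it also replaces step 14. Conjugate reduction with LiBH(s-Bu)3 at −78 °C and alkylation of the resulting lactone enolate with iodide 21 (HMPA) give the saturated α-alkyl lactone F4. LiN(i-Pr)2 and PhSeBr give the selenide F5, and H2O2 gives 23 by elimination into the ring.

The third is step 16, the cascade. The samarium enolate may be quenched before it acylates. The fallback sets out from 25 and comes back at 27. SmI2 with t-BuOH in THF at −78 °C stops after the ketyl–olefin cyclisation and gives the hydroxy lactone ester F6. LiN(SiMe3)2 (3 equiv, THF, −78 → 0 °C) then closes ring D by Dieckmann condensation through the lactone enolate, which is more acidic than the ester α-position, and gives 27.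

**Further compounds**
F1 | step 9 | methyl 3-[1-(hydroxymethyl)-2,3-bis(TBSOCH2)-3-methylcyclohexyl]propanoate (Giese adduct) | COC(=O)CC[C@]1(CO)CCC[C@](C)(CO[Si](C)(C)C(C)(C)C)[C@H]1CO[Si](C)(C)C(C)(C)C
F2 | step 9 | 7,8-bis(TBSOCH2)-8-methyl-2-oxaspiro[5.5]undecan-3-one (4,5-dihydro-15) | O=C1OC[C@@]2(CC1)CCC[C@](C)(CO[Si](C)(C)C(C)(C)C)[C@H]2CO[Si](C)(C)C(C)(C)C
F3 | step 9 | 4-(phenylselanyl) derivative of F2 | O=C1OC[C@@]2(CC1[Se]c1ccccc1)CCC[C@](C)(CO[Si](C)(C)C(C)(C)C)[C@H]2CO[Si](C)(C)C(C)(C)C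
F4 | step 10 | 4,5-dihydro-23 (saturated α-alkyl lactone) | O=C1OC[C@@]2(CC1C[C@@H](CC=C)CC(=O)OC)CCC[C@](C)(CO[Si](C)(C)C(C)(C)C)[C@H]2CO[Si](C)(C)C(C)(C)C
F5 | step 10 | 4-(phenylselanyl) derivative of F4 | O=C1OC[C@@]2(CC1([Se]c1ccccc1)C[C@@H](CC=C)CC(=O)OC)CCC[C@](C)(CO[Si](C)(C)C(C)(C)C)[C@H]2CO[Si](C)(C)C(C)(C)C
F6 | step 16 | tricyclic hydroxy lactone ester (ring C closed, C-8 protonated, ester arm intact) | COC(=O)C[C@@H]1C[C@@H](O)[C@H]2[C@@]3(CCC[C@](C)(CO[Si](C)(C)C(C)(C)C)[C@H]3CO[Si](C)(C)C(C)(C)C)COC(=O)C2C1
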